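The route rests on breaking the C1–C9 bond of the six-membered ring (C1, C2, C6, C7, C8, C9). C1 is the 1,1-disubstituted carbon of the exocyclic methylene and sits next to the oxygenated C9, so this bond is the union of a 2-metallo-1-alkene with an aldehyde. A nickel/chromium-catalysed, cathode-driven Nozaki–Hiyama–Kishi closure forms this bond, the trans-fused hydrindane, the C9 stereocentre and the one free hydroxyl that must carry the angelate, all in a single operation. Its precursor is a fully substituted cyclopentane: C2 bears a 1-iodovinyl group, C4 the acetate, C5 the (Z)-ethylidene and C6 the chain C7(isopropyl)–C8(silyloxy)–C9 aldehyde.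

Key step: step 17

Remark: atom labels C1–C9 are those of the target and are kept for every intermediate; the C8 carbinol is set by hydride addition to a C8 ketone (steps 11 and 12) because Felkin–Anh addition of the dithiane anion to the C8 aldehyde is expected to favour the 8-epimer.

Step 1
Reactants: 1 (R)-4-(tert-butyldimethylsilyloxy)cyclopent-2-en-1-one; 2 (1-bromovinyl)trimethylsilane
Product: 5 (R)-4-[1-(trimethylsilyl)vinyl]cyclopent-2-en-1-one, via Grignard reagent 3 (not isolated), via trans adduct ketone 4 (not isolated)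
Conditions: 2, Mg, THF, reflux; CuBr·SMe2 (10 mol%), 1, THF, −78 °C; aq NH4Cl; crude, DBU, CH2Cl2, 0 °C, short contact
Reagents that add atoms: none
Why: Copper-catalysed conjugate addition of the α-silylvinyl Grignard reagent occurs anti to the silyloxy group, and brief DBU treatment then expels silanol by E1cB elimination, so the old stereocentre sets C2 (R) before it is erased.

Step 2
Reactants: 5 (R)-4-[1-(trimethylsilyl)vinyl]cyclopent-2-en-1-one
Product: 6 (R)-2-iodo-4-[1-(trimethylsilyl)vinyl]cyclopent-2-en-1-one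
Conditions: I2, pyridine, CH2Cl2, 0 °C → rt
Reagents that add atoms: iodine, II
Why: α-Iodination of an enone by the pyridine-mediated addition–iodination–elimination sequence (Baylis–Hillman-type α-halogenation) functionalises only C5, the pyridine-complexed iodine being too mild to attack the vinylsilane.

Step 3
Reactants: 6 (R)-2-iodo-4-[1-(trimethylsilyl)vinyl]cyclopent-2-en-1-one
Product: 7 (1S,4R)-2-iodo-4-[1-(trimethylsilyl)vinyl]cyclopent-2-en-1-ol
Conditions: NaBH4, CeCl3·7H2O, MeOH, −78 °C
Reagents that add atoms: none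
Why: Luche 1,2-reduction delivers hydride to the carbonyl face anti to the C2 substituent and should give the cis alcohol, which sets C4 (S).

Step 4
Reactants: 7 (1S,4R)-2-iodo-4-[1-(trimethylsilyl)vinyl]cyclopent-2-en-1-ol
Product: 8 triethyl{[(1S,4R)-2-iodo-4-[1-(trimethylsilyl)vinyl]cyclopent-2-en-1-yl]oxy}silane
Conditions: Et3SiCl, imidazole, DMF, 0 °C → rt
Reagents that add atoms: chlorotriethylsilane, CC[Si](Cl)(CC)CC
Why: Standard silylation of a secondary alcohol gives an ether that survives the organometallic and hydride steps and can later be cleaved beside a hindered tert-butyldimethylsilyl ether.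

Step 5
Reactants: 8 triethyl{[(1S,4R)-2-iodo-4-[1-(trimethylsilyl)vinyl]cyclopent-2-en-1-yl]oxy}silane; 9 N-methoxy-N-methylacetamide
Product: 11 1-[(3R,5S)-5-(triethylsilyloxy)-3-[1-(trimethylsilyl)vinyl]cyclopent-1-en-1-yl]ethan-1-one, via cyclopentenyllithium 10 (not isolated)
Conditions: t-BuLi (2.0 equiv), Et2O, −78 °C; then 9, −78 → 0 °C
Reagents that add atoms: none
Why: Iodine–lithium exchange, far faster at −78 °C than any addition to the vinylsilane, gives an alkenyllithium whose acylation in a Weinreb ketone synthesis stops at the ketone because the chelated tetrahedral intermediate survives until work-up.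

Step 6
Reactants: 11 1-[(3R,5S)-5-(triethylsilyloxy)-3-[1-(trimethylsilyl)vinyl]cyclopent-1-en-1-yl]ethan-1-one
Product: 12 (1R)-1-[(3R,5S)-5-(triethylsilyloxy)-3-[1-(trimethylsilyl)vinyl]cyclopent-1-en-1-yl]ethan-1-ol
Conditions: (S)-2-methyl-CBS-oxazaborolidine (0.3 equiv), catecholborane, toluene, −78 °C
Reagents that add atoms: none
Why: Corey–Bakshi–Shibata reduction with the (S)-oxazaborolidine treats the cyclopentenyl group as the large and methyl as the small ketone substituent and should give the (R)-carbinol under catalyst control, catecholborane at low temperature leaving the alkenes untouched.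

Step 7
Reactants: 12 (1R)-1-[(3R,5S)-5-(triethylsilyloxy)-3-[1-(trimethylsilyl)vinyl]cyclopent-1-en-1-yl]ethan-1-ol; 13 3-methylbutanoyl chloride
Product: 14 (1R)-1-[(3R,5S)-5-(triethylsilyloxy)-3-[1-(trimethylsilyl)vinyl]cyclopent-1-en-1-yl]ethyl 3-methylbutanoate
Conditions: pyridine, DMAP (cat), CH2Cl2, 0 °C → rt
Reagents that add atoms: none
Why: DMAP-catalysed acylation of the secondary allylic alcohol with the acid chloride forms the ester at oxygen and leaves the carbinol configuration untouched.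

Step 8
Reactants: 14 (1R)-1-[(3R,5S)-5-(triethylsilyloxy)-3-[1-(trimethylsilyl)vinyl]cyclopent-1-en-1-yl]ethyl 3-methylbutanoate
Product: 17 (2S)-3-methyl-2-[(1S,2Z,3S,5R)-2-ethylidene-3-(triethylsilyloxy)-5-[1-(trimethylsilyl)vinyl]cyclopentyl]butan-1-ol, via silyl ketene acetal 15 (not isolated), via trimethylsilyl ester 16 (not isolated)
Conditions: LiN(i-Pr)2, THF, −78 °C; Me3SiCl, −78 → 50 °C; then LiAlH4, 0 °C → rt
Reagents that add atoms: none
Why: In this Ireland–Claisen rearrangement kinetic enolisation in THF gives the (E)-silyl ketene acetal, which should rearrange through a chair transition state on the cyclopentene face anti to the C2 and C4 substituents with the carbinol methyl pseudo-equatorial, so that chirality transfer from the (R)-carbinol sets C6, C7 (anti) and the (Z)-ethylidene together before LiAlH4 reduces the silyl ester in the same pot.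

Step 9
Reactants: 17 (2S)-3-methyl-2-[(1S,2Z,3S,5R)-2-ethylidene-3-(triethylsilyloxy)-5-[1-(trimethylsilyl)vinyl]cyclopentyl]butan-1-ol
Product: 18 (2S)-3-methyl-2-[(1S,2Z,3S,5R)-2-ethylidene-3-(triethylsilyloxy)-5-[1-(trimethylsilyl)vinyl]cyclopentyl]butanal
Conditions: Dess–Martin periodinane, NaHCO3, CH2Cl2, 0 °C → rt
Reagents that add atoms: none
Why: Dess–Martin oxidation of the primary alcohol under buffered non-basic conditions should not epimerise the hindered C7 centre.

Step 10
Reactants: 18 (2S)-3-methyl-2-[(1S,2Z,3S,5R)-2-ethylidene-3-(triethylsilyloxy)-5-[1-(trimethylsilyl)vinyl]cyclopentyl]butanal; 19 1,3-dithiane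
Product: 21 (2S)-1-(1,3-dithian-2-yl)-3-methyl-2-[(1S,2Z,3S,5R)-2-ethylidene-3-(triethylsilyloxy)-5-[1-(trimethylsilyl)vinyl]cyclopentyl]butan-1-ol as a mixture of C8 epimers, via 2-lithio-1,3-dithiane 20 (not isolated)
Conditions: 19, n-BuLi, THF, −30 °C; then 18, −78 °C
Reagents that add atoms: none
Why: Corey–Seebach addition of the dithiane anion as a formyl anion equivalent builds the C8–C9 bond, and the configuration formed at C8 does not matter because step 11 erases it.

Step 11
Reactants: 21 (2S)-1-(1,3-dithian-2-yl)-3-methyl-2-[(1S,2Z,3S,5R)-2-ethylidene-3-(triethylsilyloxy)-5-[1-(trimethylsilyl)vinyl]cyclopentyl]butan-1-ol (C8 epimers)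
Product: 22 (2S)-1-(1,3-dithian-2-yl)-3-methyl-2-[(1S,2Z,3S,5R)-2-ethylidene-3-(triethylsilyloxy)-5-[1-(trimethylsilyl)vinyl]cyclopentyl]butan-1-one
Conditions: SO3·pyridine, DMSO, i-Pr2NEt, CH2Cl2, 0 °C
Reagents that add atoms: none
Why: Parikh–Doering oxidation converges both carbinol epimers on one 2-acyl-1,3-dithiane without oxidising sulfur, and the acidic dithiane C–H shields the hindered C7–H from enolisation.

Step 12
Reactants: 22 (2S)-1-(1,3-dithian-2-yl)-3-methyl-2-[(1S,2Z,3S,5R)-2-ethylidene-3-(triethylsilyloxy)-5-[1-(trimethylsilyl)vinyl]cyclopentyl]butan-1-one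
Product: 23 (1S,2S)-1-(1,3-dithian-2-yl)-3-methyl-2-[(1S,2Z,3S,5R)-2-ethylidene-3-(triethylsilyloxy)-5-[1-(trimethylsilyl)vinyl]cyclopentyl]butan-1-ol
Conditions: i-Bu2AlH, CH2Cl2, −78 °C
Reagents that add atoms: none
Why: In this Felkin–Anh-controlled hydride reduction the substituted cyclopentyl branch at C7 acts as the large group antiperiplanar to the incoming hydride and the C7 hydrogen sits next to the bulky dithianyl group, so attack should give the 7,8-anti alcohol (8S).

Step 13
Reactants: 23 (1S,2S)-1-(1,3-dithian-2-yl)-3-methyl-2-[(1S,2Z,3S,5R)-2-ethylidene-3-(triethylsilyloxy)-5-[1-(trimethylsilyl)vinyl]cyclopentyl]butan-1-ol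
Product: 24 tert-butyl{[(1S,2S)-1-(1,3-dithian-2-yl)-3-methyl-2-[(1S,2Z,3S,5R)-2-ethylidene-3-(triethylsilyloxy)-5-[1-(trimethylsilyl)vinyl]cyclopentyl]butyl]oxy}dimethylsilane
Conditions: t-BuMe2SiOTf, 2,6-lutidine, CH2Cl2, −78 → 0 °C
Reagents that add atoms: tert-butyldimethylsilyl trifluoromethanesulfonate, CC(C)(C)[Si](C)(C)OS(=O)(=O)C(F)(F)F
Why: Silylation of the hindered secondary alcohol with the silyl triflate and a hindered base is standard protecting-group chemistry that leaves the C4 triethylsilyl ether, the dithiane and the vinylsilane unchanged.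

Step 14
Reactants: 24 tert-butyl{[(1S,2S)-1-(1,3-dithian-2-yl)-3-methyl-2-[(1S,2Z,3S,5R)-2-ethylidene-3-(triethylsilyloxy)-5-[1-(trimethylsilyl)vinyl]cyclopentyl]butyl]oxy}dimethylsilane
Product: 26 (1S,2Z,3S,4R)-3-[(1S,2S)-1-(tert-butyldimethylsilyloxy)-1-(1,3-dithian-2-yl)-3-methylbutan-2-yl]-2-ethylidene-4-[1-(trimethylsilyl)vinyl]cyclopentyl acetate, via C4 alcohol 25 (not isolated)
Conditions: PPTS, MeOH/CH2Cl2, 0 °C; concentrate; Ac2O, pyridine, DMAP, CH2Cl2, rt
Reagents that add atoms: acetic anhydride, CC(=O)OC(C)=O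
Why: Acid-catalysed methanolysis removes the less hindered triethylsilyl ether selectively beside the hindered tert-butyldimethylsilyl ether, and DMAP-catalysed acetylation then installs the C4 acetate with retention.

Step 15
Reactants: 26 (1S,2Z,3S,4R)-3-[(1S,2S)-1-(tert-butyldimethylsilyloxy)-1-(1,3-dithian-2-yl)-3-methylbutan-2-yl]-2-ethylidene-4-[1-(trimethylsilyl)vinyl]cyclopentyl acetate
Product: 27 (1S,2Z,3S,4R)-3-[(2S,3S)-2-(tert-butyldimethylsilyloxy)-4-methyl-1-oxopentan-3-yl]-2-ethylidene-4-[1-(trimethylsilyl)vinyl]cyclopentyl acetate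
Conditions: MeI, CaCO3, MeCN/H2O (9:1), 45 °C
Reagents that add atoms: water, O
Why: Alkylative dithiane hydrolysis (S-methylation followed by hydrolysis of the activated thioacetal) unmasks the C9 aldehyde under buffered conditions that should neither epimerise the α-silyloxy centre nor touch the acetate or the vinylsilane.

Step 16
Reactants: 27 (1S,2Z,3S,4R)-3-[(2S,3S)-2-(tert-butyldimethylsilyloxy)-4-methyl-1-oxopentan-3-yl]-2-ethylidene-4-[1-(trimethylsilyl)vinyl]cyclopentyl acetate
Product: 28 (1S,2Z,3S,4R)-3-[(2S,3S)-2-(tert-butyldimethylsilyloxy)-4-methyl-1-oxopentan-3-yl]-2-ethylidene-4-(1-iodovinyl)cyclopentyl acetate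
Conditions: N-iodosuccinimide (1.2 equiv), (CF3)2CHOH, 0 °C
Reagents that add atoms: N-iodosuccinimide, O=C1CCC(=O)N1I
Why: In this ipso-iododesilylation iodonium attack on the vinylsilane is followed by irreversible loss of the silyl group, whereas iodonium formation at the hindered acetate-deactivated ethylidene is reversible and finds no good nucleophile in the fluorinated alcohol.

Step 17
Reactants: 28 (1S,2Z,3S,4R)-3-[(2S,3S)-2-(tert-butyldimethylsilyloxy)-4-methyl-1-oxopentan-3-yl]-2-ethylidene-4-(1-iodovinyl)cyclopentyl acetate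
Product: 29 (2R,4S,5Z,6R,7S,8S,9S)-4-acetoxy-8-(tert-butyldimethylsilyloxy)-5-ethylidene-7-isopropyl-1-methylidene-trans-hydrindan-9-ol (target numbering)
Conditions: CrCl3 (20 mol%), NiCl2 (2 mol%), 2,9-dimethyl-1,10-phenanthroline (2 mol%), Cp2ZrCl2 (1.2 equiv), LiCl, DMF, undivided cell, Al anode, Ni-foam cathode, constant current, rt, slow addition of 28 (final 5 mM)
Reagents that add atoms: none
Why: The cathode keeps chromium in the divalent state; zerovalent nickel inserts into the C1–I bond, the alkenyl group passes to trivalent chromium, and the alkenylchromium adds to the C9 aldehyde, the alkoxide being handed to zirconium so that chromium turns over. The closest known reaction type is the intramolecular nickel/chromium Nozaki–Hiyama–Kishi cyclisation of a 2-iodoalkene onto an aldehyde, run here with electrochemical chromium turnover. The six-membered ring (C1, C2, C6, C7, C8, C9) closes in a 6-exo-trig mode and is trans-fused to the cyclopentane because the C2 and C6 branches are trans and both sit equatorial in a chair-like transition state. The new C9 stereocentre is controlled by the C8 silyloxy group, which is axial in that chair: the non-chelating silyl ether favours the aldehyde C=O antiperiplanar to the C8–O bond (opposed dipoles) and keeps the metal alkoxide out of the plane of the forming exocyclic methylene, which should give the axial 9-hydroxyl trans to the 8-silyloxy group (9S). The step also needs chemoselectivity, which is secured because alkenylchromium reagents add to aldehydes but not to the acetate or the silyl ether, while high dilution suppresses intermolecular coupling.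

Step 18
Reactants: 29 (2R,4S,5Z,6R,7S,8S,9S)-4-acetoxy-8-(tert-butyldimethylsilyloxy)-5-ethylidene-7-isopropyl-1-methylidene-trans-hydrindan-9-ol; 30 angelic acid
Product: 32 9-angelate of 29, via mixed anhydride 31 (not isolated)
Conditions: 30, 2,4,6-trichlorobenzoyl chloride, Et3N, toluene, rt; then 29, 80 °C
Reagents that add atoms: none
Why: Yamaguchi esterification through the mixed 2,4,6-trichlorobenzoic anhydride, run without DMAP, acylates the only free hydroxyl (C9) and avoids the nucleophile-induced isomerisation of the angelate to the tiglate.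

Step 19
Reactants: 32 9-angelate of 29
Product: 33 CNP0210397.1 (target)
Conditions: HF·pyridine, pyridine, THF, 0 °C → rt
Reagents that add atoms: none
Why: Buffered fluoride desilylation removes the C8 silyl ether without cleaving either ester, and the trans-diaxial C8/C9 arrangement on the rigid trans-hydrindane disfavours 1,2-acyl migration.

Compound list
1 | (R)-4-(tert-butyldimethylsilyloxy)cyclopent-2-en-1-one | O=C1C=C[C@H](O[Si](C)(C)C(C)(C)C)C1 | starting material
2 | (1-bromovinyl)trimethylsilane | C=C(Br)[Si](C)(C)C | starting material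
3 | [1-(trimethylsilyl)vinyl]magnesium bromide | C=C([Mg]Br)[Si](C)(C)C | intermediate (not isolated)
4 | (3R,4R)-4-(tert-butyldimethylsilyloxy)-3-[1-(trimethylsilyl)vinyl]cyclopentan-1-one (trans) | O=C1C[C@@H](C(=C)[Si](C)(C)C)[C@H](O[Si](C)(C)C(C)(C)C)C1 | intermediate (not isolated)
5 | (R)-4-[1-(trimethylsilyl)vinyl]cyclopent-2-en-1-one | C=C([Si](C)(C)C)[C@@H]1CC(=O)C=C1 | intermediate
6 | (R)-2-iodo-4-[1-(trimethylsilyl)vinyl]cyclopent-2-en-1-one | C=C([Si](C)(C)C)[C@@H]1CC(=O)C(I)=C1 | intermediate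
7 | (1S,4R)-2-iodo-4-[1-(trimethylsilyl)vinyl]cyclopent-2-en-1-ol (cis) | C=C([Si](C)(C)C)[C@@H]1C[C@H](O)C(I)=C1 | intermediate
8 | triethyl{[(1S,4R)-2-iodo-4-[1-(trimethylsilyl)vinyl]cyclopent-2-en-1-yl]oxy}silane | C=C([Si](C)(C)C)[C@@H]1C[C@H](O[Si](CC)(CC)CC)C(I)=C1 | intermediate
9 | N-methoxy-N-methylacetamide | CON(C)C(C)=O | starting material
10 | [(3R,5S)-5-(triethylsilyloxy)-3-[1-(trimethylsilyl)vinyl]cyclopent-1-en-1-yl]lithium | C=C([Si](C)(C)C)[C@@H]1C[C@H](O[Si](CC)(CC)CC)C([Li])=C1 | intermediate (not isolated)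
11 | 1-[(3R,5S)-5-(triethylsilyloxy)-3-[1-(trimethylsilyl)vinyl]cyclopent-1-en-1-yl]ethan-1-one | C=C([Si](C)(C)C)[C@@H]1C[C@H](O[Si](CC)(CC)CC)C(C(C)=O)=C1 | intermediate
12 | (1R)-1-[(3R,5S)-5-(triethylsilyloxy)-3-[1-(trimethylsilyl)vinyl]cyclopent-1-en-1-yl]ethan-1-ol | C=C([Si](C)(C)C)[C@@H]1C[C@H](O[Si](CC)(CC)CC)C([C@@H](C)O)=C1 | intermediate
13 | 3-methylbutanoyl chloride (isovaleryl chloride) | CC(C)CC(=O)Cl | starting material
14 | (1R)-1-[(3R,5S)-5-(triethylsilyloxy)-3-[1-(trimethylsilyl)vinyl]cyclopent-1-en-1-yl]ethyl 3-methylbutanoate | C=C([Si](C)(C)C)[C@@H]1C[C@H](O[Si](CC)(CC)CC)C([C@@H](C)OC(=O)CC(C)C)=C1 | intermediate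
15 | (E)-trimethylsilyl ketene acetal of 14 (isopropyl cis to the allylic oxygen) | C=C([Si](C)(C)C)[C@@H]1C[C@H](O[Si](CC)(CC)CC)C([C@@H](C)O/C(O[Si](C)(C)C)=C\C(C)C)=C1 | intermediate (not isolated)
16 | trimethylsilyl (2S)-3-methyl-2-[(1S,2Z,3S,5R)-2-ethylidene-3-(triethylsilyloxy)-5-[1-(trimethylsilyl)vinyl]cyclopentyl]butanoate | C=C([Si](C)(C)C)[C@@H]1C[C@H](O[Si](CC)(CC)CC)/C(=C\C)[C@H]1[C@H](C(C)C)C(=O)O[Si](C)(C)C | intermediate (not isolated)
17 | (2S)-3-methyl-2-[(1S,2Z,3S,5R)-2-ethylidene-3-(triethylsilyloxy)-5-[1-(trimethylsilyl)vinyl]cyclopentyl]butan-1-ol | C=C([Si](C)(C)C)[C@@H]1C[C@H](O[Si](CC)(CC)CC)/C(=C\C)[C@H]1[C@H](C(C)C)CO | intermediate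
18 | (2S)-3-methyl-2-[(1S,2Z,3S,5R)-2-ethylidene-3-(triethylsilyloxy)-5-[1-(trimethylsilyl)vinyl]cyclopentyl]butanal | C=C([Si](C)(C)C)[C@@H]1C[C@H](O[Si](CC)(CC)CC)/C(=C\C)[C@H]1[C@H](C(C)C)C=O | intermediate
19 | 1,3-dithiane | C1CSCSC1 | starting material
20 | 2-lithio-1,3-dithiane | [Li]C1SCCCS1 | intermediate (not isolated)
21 | (2S)-1-(1,3-dithian-2-yl)-3-methyl-2-[(1S,2Z,3S,5R)-2-ethylidene-3-(triethylsilyloxy)-5-[1-(trimethylsilyl)vinyl]cyclopentyl]butan-1-ol, both C8 epimers | C=C([Si](C)(C)C)[C@@H]1C[C@H](O[Si](CC)(CC)CC)/C(=C\C)[C@H]1[C@H](C(C)C)C(O)C2SCCCS2 | intermediate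
22 | (2S)-1-(1,3-dithian-2-yl)-3-methyl-2-[(1S,2Z,3S,5R)-2-ethylidene-3-(triethylsilyloxy)-5-[1-(trimethylsilyl)vinyl]cyclopentyl]butan-1-one | C=C([Si](C)(C)C)[C@@H]1C[C@H](O[Si](CC)(CC)CC)/C(=C\C)[C@H]1[C@H](C(C)C)C(=O)C2SCCCS2 | intermediate
23 | (1S,2S)-1-(1,3-dithian-2-yl)-3-methyl-2-[(1S,2Z,3S,5R)-2-ethylidene-3-(triethylsilyloxy)-5-[1-(trimethylsilyl)vinyl]cyclopentyl]butan-1-ol | C=C([Si](C)(C)C)[C@@H]1C[C@H](O[Si](CC)(CC)CC)/C(=C\C)[C@H]1[C@H](C(C)C)[C@H](O)C2SCCCS2 | intermediate
24 | tert-butyl{[(1S,2S)-1-(1,3-dithian-2-yl)-3-methyl-2-[(1S,2Z,3S,5R)-2-ethylidene-3-(triethylsilyloxy)-5-[1-(trimethylsilyl)vinyl]cyclopentyl]butyl]oxy}dimethylsilane | C=C([Si](C)(C)C)[C@@H]1C[C@H](O[Si](CC)(CC)CC)/C(=C\C)[C@H]1[C@H](C(C)C)[C@H](O[Si](C)(C)C(C)(C)C)C2SCCCS2 | intermediate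
25 | (1S,2Z,3S,4R)-3-[(1S,2S)-1-(tert-butyldimethylsilyloxy)-1-(1,3-dithian-2-yl)-3-methylbutan-2-yl]-2-ethylidene-4-[1-(trimethylsilyl)vinyl]cyclopentan-1-ol | C=C([Si](C)(C)C)[C@@H]1C[C@H](O)/C(=C\C)[C@H]1[C@H](C(C)C)[C@H](O[Si](C)(C)C(C)(C)C)C2SCCCS2 | intermediate (not isolated)
26 | (1S,2Z,3S,4R)-3-[(1S,2S)-1-(tert-butyldimethylsilyloxy)-1-(1,3-dithian-2-yl)-3-methylbutan-2-yl]-2-ethylidene-4-[1-(trimethylsilyl)vinyl]cyclopentyl acetate | C=C([Si](C)(C)C)[C@@H]1C[C@H](OC(C)=O)/C(=C\C)[C@H]1[C@H](C(C)C)[C@H](O[Si](C)(C)C(C)(C)C)C2SCCCS2 | intermediate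
27 | (1S,2Z,3S,4R)-3-[(2S,3S)-2-(tert-butyldimethylsilyloxy)-4-methyl-1-oxopentan-3-yl]-2-ethylidene-4-[1-(trimethylsilyl)vinyl]cyclopentyl acetate | C=C([Si](C)(C)C)[C@@H]1C[C@H](OC(C)=O)/C(=C\C)[C@H]1[C@H](C(C)C)[C@H](O[Si](C)(C)C(C)(C)C)C=O | intermediate
28 | (1S,2Z,3S,4R)-3-[(2S,3S)-2-(tert-butyldimethylsilyloxy)-4-methyl-1-oxopentan-3-yl]-2-ethylidene-4-(1-iodovinyl)cyclopentyl acetate (key-step precursor) | C=C(I)[C@@H]1C[C@H](OC(C)=O)/C(=C\C)[C@H]1[C@H](C(C)C)[C@H](O[Si](C)(C)C(C)(C)C)C=O | intermediate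
29 | (2R,4S,5Z,6R,7S,8S,9S)-4-acetoxy-8-(tert-butyldimethylsilyloxy)-5-ethylidene-7-isopropyl-1-methylidene-trans-hydrindan-9-ol (target numbering; key-step product) | C=C1[C@@H]2C[C@H](OC(C)=O)/C(=C\C)[C@H]2[C@H](C(C)C)[C@H](O[Si](C)(C)C(C)(C)C)[C@H]1O | intermediate
30 | angelic acid, (Z)-2-methylbut-2-enoic acid | C/C=C(/C)C(=O)O | starting material
31 | angelic 2,4,6-trichlorobenzoic anhydride | C/C=C(/C)C(=O)OC(=O)c1c(Cl)cc(Cl)cc1Cl | intermediate (not isolated)
32 | (2R,4S,5Z,6R,7S,8S,9S)-4-acetoxy-8-(tert-butyldimethylsilyloxy)-5-ethylidene-7-isopropyl-1-methylidene-trans-hydrindan-9-yl (Z)-2-methylbut-2-enoate | C=C1[C@@H]2C[C@H](OC(C)=O)/C(=C\C)[C@H]2[C@H](C(C)C)[C@H](O[Si](C)(C)C(C)(C)C)[C@H]1OC(=O)/C(C)=C\C | intermediate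
33 | CNP0210397.1, (2R,4S,5Z,6R,7S,8S,9S)-4-acetoxy-5-ethylidene-8-hydroxy-7-isopropyl-1-methylidene-trans-hydrindan-9-yl (Z)-2-methylbut-2-enoate | C=C1[C@@H]2C[C@H](OC(C)=O)/C(=C\C)[C@H]2[C@H](C(C)C)[C@H](O)[C@H]1OC(=O)/C(C)=C\C | target

Total step count: 19 (steps 1, 8 and 14 each telescope two operations).
Longest linear sequence: 19 steps, from 1.

Steps most likely to fail

1. Step 17 (ring closure). What may go wrong: poor facial selectivity at the aldehyde, so that the hydroxyl forms cis to the C8 silyl ether. Oxidation and re-reduction would not correct this, because hydride should enter a C9 ketone anti to the axial C8 silyloxy group and return the same epimer. Fallback: setting out from 28, the closure is run as before and the 9-epi alcohol F1 that then predominates is esterified with angelic acid 30 under Mitsunobu conditions (PPh3, diisopropyl azodicarboxylate, toluene, 0 °C). This inverts C9 by SN2 displacement, installs the angelate in the same operation and rejoins the route at 32.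

2. Step 8 (Ireland–Claisen rearrangement). What may go wrong: erosion of the C7 configuration through incomplete (E)-selective enolisation or a competing boat-like transition state under the cyclopentene. Fallback: setting out from 12, an Eschenmoser–Claisen rearrangement with 1,1-dimethoxy-N,N,3-trimethylbutan-1-amine (made from N,N-dimethyl-3-methylbutanamide; xylene, 140 °C) forms the ketene N,O-acetal under neutral conditions. Its geometry is fixed by allylic strain rather than by kinetic deprotonation, and the rearrangement should give the N,N-dimethylamide F2. Reduction of F2 with LiH2NBH3 (THF, 0 °C → rt) rejoins the route at 17.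

3. Step 12 (hydride reduction). What may go wrong: poor or reversed facial selectivity in hydride delivery to the C8 ketone. Fallback: the stereocentre is taken from the carbon–carbon bond formation instead. Setting out from 18, the dithiane addition of step 10 follows the same Felkin–Anh preference with the roles of nucleophile and hydrogen exchanged, so it favours the C8 epimer that the reduction disfavours. The 8S component of 21 is separated and used directly as 23, where the route is rejoined; the 8R component is recycled through 22. No new compound is made (F0).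

Further compounds
F1 | step 17 | (2R,4S,5Z,6R,7S,8S,9R)-4-acetoxy-8-(tert-butyldimethylsilyloxy)-5-ethylidene-7-isopropyl-1-methylidene-trans-hydrindan-9-ol (9-epimer of 29) | C=C1[C@@H]2C[C@H](OC(C)=O)/C(=C\C)[C@H]2[C@H](C(C)C)[C@H](O[Si](C)(C)C(C)(C)C)[C@@H]1O
F2 | step 8 | (2S)-N,N,3-trimethyl-2-[(1S,2Z,3S,5R)-2-ethylidene-3-(triethylsilyloxy)-5-[1-(trimethylsilyl)vinyl]cyclopentyl]butanamide | C=C([Si](C)(C)C)[C@@H]1C[C@H](O[Si](CC)(CC)CC)/C(=C\C)[C@H]1[C@H](C(C)C)C(=O)N(C)C
F0 | step 12 | none | none
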